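All runs are calculated from invented constants, noise included.

The closed, stirred vessel holds substrate and partner at constant volume and temperature, and it makes mono adduct, which partner can attack further.

common to all: substrate 0.32 M
- amber: partner 0.81 equiv; run made earlier
- ochre: partner 5.5 equiv; run made earlier
- Monday's: partner 1.00 equiv; time 5.0 h
- Thursday's: partner 2.00 equiv; time 5.0 h
- Tuesday's: partner 4.00 equiv; time 5.0 h
- Sunday's: partner 8.00 equiv; time 5.0 h

| run | time / h | mono adduct / % | substrate / % |
|---|---|---|---|
| amber | 0.417 | 21.1 | 59.8 |
| amber | 1.00 | 35.2 | 35.8 |
| amber | 2.00 | 44.7 | 21.1 |
| amber | 5.00 | 50.9 | 10.4 |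
| ochre | 0.417 | 53.3 | 11.0 |
| ochre | 1.00 | 44.6 | 4.6 |
| ochre | 2.00 | 28.9 | 1.5 |
| ochre | 5.00 | 5.1 | 0 |

(each reading ± 1 percentage point)

- a reading or a percentage of mono adduct counts all its forms, free or not
- the concentration of mono adduct that is asked is that of its free form alone
- "hardly changes" means that all values lie within two and a half points (for a concentration: within two and a half percent of the largest)
- a reading of substrate is of its free form alone

1. [mono adduct] (only what is free in solution) at the end for Monday's, Thursday's, Tuesday's, Sunday's, in this order
2. how the row runs (falls, then rises / rises all the way / rises, then falls / falls all the way / hardly changes)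

The bench rule for such a chain is a balance: each substrate lost has taken at least one partner, so the substrate lost should stay within the partner charged. The amber run breaks this rule. By 5.00 h it has lost 89.6% of its substrate on a charge of 0.81 equiv, a ratio of 1.11, and the loss is larger than the charge. Already at 0.417 h the mono reading in amber is about half of the substrate lost. A second substrate therefore seems to sit on mono adduct, absent from the substrate reading and present inside the mono reading.

At 2.00 h in amber, counting nothing beyond mono adduct, the held share is 34.2% and the free mono adduct is 10.5%. This gives 48.2 L mol⁻¹ for the capture constant K, an association constant: the held pair's concentration over the product of free substrate and free mono adduct. K is a reading that carries the scatter of a small difference, and any bis adduct present would raise it, because it would swell the held share and shrink the free mono adduct by the same amount.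

Held fixed, K turns two readings into a free concentration: the mono reading divided by one plus K times the free substrate concentration. This reckoning gives 0.0625 M for amber at 5.00 h, the neighbour of Monday's. The ochre run, at 5.5 equiv, has 0% substrate at 5.00 h, so its whole reading is free, 0.0163 M.

The forecast, holding that “free substrate hides in a reversible complex with mono adduct”, gives 0.087 M, 0.097 M, 0.043 M and 0.002 M, a row that rises, then falls. Its constant is about 30 per molar against 48.2 L mol⁻¹ here, and its Monday's value stands against the 0.0625 M read from amber.

The flasks give 0.0661 M, 0.0752 M, 0.0392 M and 3.58 × 10⁻⁴ M, a row that rises, then falls.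

    substrate + partner → mono adduct (k = 8.10 × 10⁻⁴ L mol⁻¹ s⁻¹)
    partner + mono adduct → bis adduct (k = 3.20 × 10⁻⁴ L mol⁻¹ s⁻¹)
    partner + bis adduct → triple product (k = 7.70 × 10⁻⁴ L mol⁻¹ s⁻¹)
    substrate + mono adduct ⇌ idle adduct, settled at all times (K = 55.0 L mol⁻¹)

In Monday's flask, with the other concentrations as charged, substrate has a half-life of 0.74 h by the making of mono adduct, shorter than the 1.9 h of free mono adduct by the making of bis adduct. At 5.0 h in Monday's flask, the two steps use partner at a ratio of 1.0. K applied to Monday's simulated 8.46% substrate and 51.5% mono adduct gives 0.0714 M free, against 0.0661 M. Applied to Thursday's simulated 4.37% and 41.6%, it gives 0.0795 M, against 0.0752 M.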